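**Plan**
1. Cuts: (a) the bond between side-chain carbinol carbon C6 (bearing OH, CH3 and the homoprenyl chain) and dienyl CH C5; (b) the diene carbons C5, then C4/C3, back to a ring methyl ketone; (c) the ring C–Br and C–OH bonds, back to the ring alkene of (S)-limonene.
2. Enabling feature: C6 is the carbinol carbon of sulcatol with H exchanged for a dienyl group, and its neighbour C5 is an sp2 CH that can sit on boron. As a hindered benzoate the C6–H can be lithiated (polarity reversal), so two nucleophilic carbons are joined through a boron ate complex, and C–B then becomes C–OH.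
3. Forward order: the only ring, the cyclohexane, comes intact from limonene. The sequence is ring functionalisation, methyl ketone, enamide, enal, enyne, (E,E)-dienylboronic ester, union with the C8 benzoate, desilylation.
4. Stereochemistry: ring C4 comes from limonene. C1 and C2 are relayed from C4 by trans-diaxial epoxide hydrolysis, and C2 is then inverted by bromide on a cyclic sulfate. The 2E alkene comes from the HWE reaction and the 4E alkene from syn hydroboration. C6 comes from enzymatic ketone reduction, Mitsunobu inversion and stereospecific lithiation–borylation–oxidation.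
5. The ring bromide is equatorial, next to a fully substituted carbon, and has no anti-periplanar H or O, which is why it can be carried through the basic and organometallic steps.

Key step: step 13

Remark: the SMILES is read as ring (1R,2S,4S) with Br cis to the tertiary OH (Br, CH3 and side chain equatorial, OH axial) and side chain (2E,4E,6S); ring locants are C1 = C(OH)CH3, C2 = CHBr, C4 = CH bearing the side chain, and side-chain C2 is the ring-bound alkene carbon and C6 the carbinol carbon.

**Step 1**
Reactants: 1 (S)-(−)-limonene
Product: 2 (4S)-limonene 1,2-oxide (cis/trans epoxide mixture)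
Conditions: mCPBA (1.0 equiv), CH2Cl2, 0 °C
Reagents that add atoms: mCPBA, O=C(OO)c1cccc(Cl)c1
Why: Prilezhaev epoxidation picks the more electron-rich trisubstituted ring alkene over the 1,1-disubstituted isopropenyl group, and the lack of facial selectivity does not matter because both epoxides converge in step 2.

**Step 2**
Reactants: 2 (4S)-limonene 1,2-oxide
Product: 3 (1R,2R,4S)-1-methyl-4-(prop-1-en-2-yl)cyclohexane-1,2-diol (trans-diaxial diol)
Conditions: H2SO4 (cat.), H2O–acetone, 0 °C; recrystallisation
Reagents that add atoms: water, O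
Why: Acid-catalysed epoxide hydrolysis under the Fürst–Plattner rule: with the isopropenyl group equatorial, water opens the cis-oxide at C1 and the trans-oxide at C2, each in the trans-diaxial sense, so both should give the same (1R,2R) diol and C4 thereby sets C1 and C2.

**Step 3**
Reactants: 3 (1R,2R,4S)-diol
Product: 5 1-[(1S,3R,4R)-3,4-dihydroxy-4-methylcyclohexyl]ethan-1-one, via secondary ozonide 4 (not isolated)
Conditions: O3, CH2Cl2, −78 °C; then Me2S, −78 °C → rt
Reagents that add atoms: ozone, [O-][O+]=O
Why: Criegee ozonolysis with reductive work-up cleaves the only remaining alkene to the methyl ketone and touches no stereocentre.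

**Step 4**
Reactants: 5 keto diol
Product: 7 trans-fused cyclic sulfate (3aR,6S,7aR)-6-acetyl-3a-methylhexahydro-1,3,2-benzodioxathiole 2,2-dioxide, via cyclic sulfite 6 (not isolated)
Conditions: SOCl2, CH2Cl2, 0 °C → rt (HCl swept out with N2); then MeCN–H2O, RuCl3·xH2O (cat.), NaIO4, 0 °C
Reagents that add atoms: thionyl chloride, O=S(Cl)Cl; sodium periodate, [Na+].[O-]I(=O)(=O)=O
Why: Cyclic sulfate formation from a 1,2-diol (cyclic sulfite, then Ru-catalysed S-oxidation) breaks no C–O bond, so both carbinol configurations are kept, and the flexible ring can flip to place the two oxygens gauche for the trans-fused five-membered ring.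

**Step 5**
Reactants: 7 cyclic sulfate
Product: 9 1-[(1S,3S,4R)-3-bromo-4-hydroxy-4-methylcyclohexyl]ethan-1-one, via lithium bromo sulfate 8 (not isolated)
Conditions: LiBr, THF, reflux; then H2SO4 (cat.), H2O, THF, rt
Reagents that add atoms: lithium bromide, [Li+].[Br-]
Why: SN2 opening of the cyclic sulfate by bromide at the secondary carbon inverts C2 to (S) and puts Br cis to the tertiary oxygen, which is tied up as sulfate and cannot close an epoxide, and acid hydrolysis of the sulfate monoester by S–O cleavage then frees the tertiary alcohol with retention; the acetyl-bearing carbon is the equatorial, thermodynamic epimer, so enolisation cannot harm it.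

**Step 6**
Reactants: 9 bromohydrin ketone
Product: 10 1-[(1S,3S,4R)-3-bromo-4-methyl-4-(triethylsilyloxy)cyclohexyl]ethan-1-one
Conditions: TESOTf, 2,6-lutidine, CH2Cl2, −78 → 0 °C
Reagents that add atoms: triethylsilyl triflate, CC[Si](CC)(CC)OS(=O)(=O)C(F)(F)F
Why: Silylation with a silyl triflate and a hindered pyridine base covers the axial tertiary alcohol at low temperature faster than the ketone is enolised, and the TES ether removes the only acidic proton before the organometallic steps.

**Step 7**
Reactants: 10 TES-protected bromo ketone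
Product: 11 (E)-3-[(1S,3S,4R)-3-bromo-4-methyl-4-(triethylsilyloxy)cyclohexyl]-N-methoxy-N-methylbut-2-enamide
Conditions: (EtO)2P(O)CH2C(O)N(OMe)Me, NaH, THF, 0 °C → reflux; chromatography
Reagents that add atoms: diethyl (N-methoxy-N-methylcarbamoylmethyl)phosphonate, CCOP(=O)(CC(=O)N(C)OC)OCC
Why: Horner–Wadsworth–Emmons olefination of the methyl ketone places the amide trans to the bulky cyclohexyl group (E), and the weakly basic phosphonate anion leaves the equatorial bromide, which has no anti-periplanar hydrogen, untouched.

**Step 8**
Reactants: 11 Weinreb enamide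
Product: 12 (E)-3-[(1S,3S,4R)-3-bromo-4-methyl-4-(triethylsilyloxy)cyclohexyl]but-2-enal
Conditions: DIBAL-H, THF, −78 °C; aq Rochelle salt
Reagents that add atoms: none
Why: Weinreb amide reduction: the chelated tetrahedral aluminium intermediate holds until work-up, so the reaction stops at the enal without 1,4-reduction or loss of alkene geometry.

**Step 9**
Reactants: 12 enal
Product: 13 {[(1R,2S,4S)-2-bromo-1-methyl-4-[(2E)-pent-2-en-4-yn-2-yl]cyclohexyl]oxy}triethylsilane
Conditions: TMSCHN2, LDA, THF, −78 °C → rt
Reagents that add atoms: (trimethylsilyl)diazomethane, C[Si](C)(C)C=[N+]=[N-]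
Why: The Colvin rearrangement (addition of lithiated TMS-diazomethane, Peterson-type loss of silanolate, loss of N2, 1,2-hydride shift of the alkylidene carbene) homologates the enal to the terminal enyne and avoids the methanol conjugate addition that basic methanolic variants cause with enals.

**Step 10**
Reactants: 13 enyne
Product: 15 2-{(1E,3E)-4-[(1S,3S,4R)-3-bromo-4-methyl-4-(triethylsilyloxy)cyclohexyl]penta-1,3-dien-1-yl}-5,5-dimethyl-1,3,2-dioxaborinane, via catechol dienylboronate 14 (not isolated)
Conditions: catecholborane, Cy2BH (cat.), THF, rt; then neopentyl glycol, rt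
Reagents that add atoms: catecholborane, B1Oc2ccccc2O1; neopentyl glycol, OCC(C)(C)CO
Why: Syn, anti-Markovnikov hydroboration of the terminal alkyne, which reacts much faster than the trisubstituted alkene, sets the second E double bond, and transesterification exchanges catechol for the more strongly bound aliphatic diol.

**Step 11**
Reactants: 16 6-methylhept-5-en-2-one (sulcatone)
Product: 17 (R)-6-methylhept-5-en-2-ol
Conditions: (R)-selective alcohol dehydrogenase (Lactobacillus brevis type), NADP+ (cat.), i-PrOH, phosphate buffer pH 7, 30 °C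
Reagents that add atoms: none
Why: Biocatalytic anti-Prelog ketone reduction with cofactor recycling by isopropanol delivers hydride to the si face of the methyl ketone and so sets the (R) carbinol centre.

**Step 12**
Reactants: 17 (R)-6-methylhept-5-en-2-ol
Product: 18 (S)-6-methylhept-5-en-2-yl 2,4,6-triisopropylbenzoate
Conditions: 2,4,6-triisopropylbenzoic acid, PPh3, DIAD, THF, 0 °C → rt
Reagents that add atoms: 2,4,6-triisopropylbenzoic acid, CC(C)c1cc(C(C)C)c(C(=O)O)c(C(C)C)c1
Why: Mitsunobu esterification proceeds by SN2 attack of the carboxylate on the alkoxyphosphonium ion with inversion, which turns the (R)-alcohol into the (S)-benzoate and avoids acylation with the very hindered acid chloride.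

**Step 13**
Reactants: 18 (S)-triisopropylbenzoate; 15 (E,E)-dienylboronic ester
Product: 22 (3E,5E,7S)-2-[(1S,3S,4R)-3-bromo-4-methyl-4-(triethylsilyloxy)cyclohexyl]... written out as the C1-O-TES ether of the target, via lithiated benzoate 19 (not isolated), via boronate complex 20 (not isolated), via tertiary boronic ester 21 (not isolated)
Conditions: 18 (1.3 equiv), s-BuLi (1.2 equiv), TMEDA, CPME, −60 °C; 15 (1.0 equiv), −60 °C; MeOH (destroys residual 19), then → 40 °C; then H2O2, NaOH, THF–H2O, 0 °C
Reagents that add atoms: hydrogen peroxide, OO (s-BuLi, CCC(C)[Li], supplies only the lithium of 19 and 20)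
Why: s-BuLi/TMEDA, directed by the benzoate carbonyl, removes the carbinol C–H of 18 with retention to give the configurationally stable tertiary α-oxy-organolithium 19 (polarity reversal of the carbinol carbon), which attacks boron of 15 with retention to give ate complex 20; on warming, the dienyl sp2 carbon shifts from boron to carbon anti-periplanar to the departing triisopropylbenzoate (invertive 1,2-metallate rearrangement), which joins two formally nucleophilic carbons and makes the C5–C6 bond in 21. The closest known reaction type is the lithiation–borylation of unactivated secondary dialkyl triisopropylbenzoates with neopentyl glycol boronic esters, in which alkenyl boronic esters are established migrating groups. No ring is closed. The one new stereocentre is controlled only by the configuration of 18: retention, retention, inversion and the retentive C–B oxidation add up to replacement of H by the dienyl group with retention, that is (S). The migrating carbon keeps its geometry, so the preformed (E,E)-diene is transferred intact. The step needs attack at boron rather than at C–Br, and migration of carbon rather than of a glycol oxygen; this is secured because the neopentyl glycol ester keeps boron accessible, the bromide is equatorial, flanked by a fully substituted carbon and without an anti-periplanar H, the tertiary OH is masked as TES ether, and s-BuLi is kept below the amount of 18.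

**Step 14**
Reactants: 22 TES ether of the target
Product: 23 (1R,2S,4S)-2-bromo-4-[(2E,4E,6S)-6-hydroxy-6,10-dimethylundeca-2,4,9-trien-2-yl]-1-methylcyclohexan-1-ol (target)
Conditions: TBAF, THF, 0 °C → rt
Reagents that add atoms: none
Why: Fluoride-mediated desilylation under non-acidic conditions spares the ionisable tertiary dienylic alcohol, and the freed cis-bromohydrin cannot close to an epoxide because O and Br are not anti-periplanar.

**Compound list**
1 | (S)-(−)-limonene | C=C(C)[C@H]1CCC(C)=CC1 | starting material
2 | (4S)-limonene 1,2-oxide, cis/trans mixture | C=C(C)[C@H]1CCC2(C)OC2C1 | intermediate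
3 | (1R,2R,4S)-1-methyl-4-(prop-1-en-2-yl)cyclohexane-1,2-diol | C=C(C)[C@H]1CC[C@@](C)(O)[C@H](O)C1 | intermediate
4 | secondary ozonide (1,2,4-trioxolane) of 3 | CC2(OCOO2)[C@H]1CC[C@@](C)(O)[C@H](O)C1 | intermediate
5 | 1-[(1S,3R,4R)-3,4-dihydroxy-4-methylcyclohexyl]ethan-1-one | CC(=O)[C@H]1CC[C@@](C)(O)[C@H](O)C1 | intermediate
6 | cyclic sulfite of 5 (epimers at sulfur) | CC(=O)[C@H]1CC[C@@]2(C)OS(=O)O[C@@H]2C1 | intermediate
7 | cyclic sulfate of 5, (3aR,6S,7aR) | CC(=O)[C@H]1CC[C@@]2(C)OS(=O)(=O)O[C@@H]2C1 | intermediate
8 | lithium (1R,2S,4S)-4-acetyl-2-bromo-1-methylcyclohexyl sulfate | CC(=O)[C@H]1CC[C@@](C)(OS(=O)(=O)[O-])[C@@H](Br)C1.[Li+] | intermediate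
9 | 1-[(1S,3S,4R)-3-bromo-4-hydroxy-4-methylcyclohexyl]ethan-1-one | CC(=O)[C@H]1CC[C@@](C)(O)[C@@H](Br)C1 | intermediate
10 | TES ether of 9 | CC(=O)[C@H]1CC[C@@](C)(O[Si](CC)(CC)CC)[C@@H](Br)C1 | intermediate
11 | (E)-Weinreb enamide | CON(C)C(=O)/C=C(\C)[C@H]1CC[C@@](C)(O[Si](CC)(CC)CC)[C@@H](Br)C1 | intermediate
12 | (E)-enal | O=C/C=C(\C)[C@H]1CC[C@@](C)(O[Si](CC)(CC)CC)[C@@H](Br)C1 | intermediate
13 | (E)-enyne | C#C/C=C(\C)[C@H]1CC[C@@](C)(O[Si](CC)(CC)CC)[C@@H](Br)C1 | intermediate
14 | catechol (1E,3E)-dienylboronate | c1ccc2OB(/C=C/C=C(\C)[C@H]3CC[C@@](C)(O[Si](CC)(CC)CC)[C@@H](Br)C3)Oc2c1 | intermediate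
15 | neopentyl glycol (1E,3E)-dienylboronate | CC1(C)COB(/C=C/C=C(\C)[C@H]2CC[C@@](C)(O[Si](CC)(CC)CC)[C@@H](Br)C2)OC1 | intermediate
16 | 6-methylhept-5-en-2-one | CC(=O)CCC=C(C)C | starting material
17 | (R)-6-methylhept-5-en-2-ol | C[C@@H](O)CCC=C(C)C | intermediate
18 | (S)-6-methylhept-5-en-2-yl 2,4,6-triisopropylbenzoate | C[C@H](OC(=O)c1c(C(C)C)cc(C(C)C)cc1C(C)C)CCC=C(C)C | intermediate
19 | (S)-2-lithio-6-methylhept-5-en-2-yl 2,4,6-triisopropylbenzoate | C[C@]([Li])(OC(=O)c1c(C(C)C)cc(C(C)C)cc1C(C)C)CCC=C(C)C | intermediate
20 | lithium boronate (ate) complex of 19 and 15 | [Li+].C[C@]([B-]1(/C=C/C=C(\C)[C@H]2CC[C@@](C)(O[Si](CC)(CC)CC)[C@@H](Br)C2)OCC(C)(C)CO1)(OC(=O)c1c(C(C)C)cc(C(C)C)cc1C(C)C)CCC=C(C)C | intermediate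
21 | tertiary dienylic neopentyl glycol boronic ester (B in place of the C6 OH of 22; C6 is R only because B ranks lowest) | CC(C)=CCC[C@](C)(B2OCC(C)(C)CO2)/C=C/C=C(\C)[C@H]1CC[C@@](C)(O[Si](CC)(CC)CC)[C@@H](Br)C1 | intermediate
22 | ring C1-O-TES ether of the target, (2E,4E,6S) | CC(C)=CCC[C@](C)(O)/C=C/C=C(\C)[C@H]1CC[C@@](C)(O[Si](CC)(CC)CC)[C@@H](Br)C1 | intermediate
23 | (1R,2S,4S)-2-bromo-4-[(2E,4E,6S)-6-hydroxy-6,10-dimethylundeca-2,4,9-trien-2-yl]-1-methylcyclohexan-1-ol | CC(C)=CCC[C@](C)(O)/C=C/C=C(\C)[C@H]1CC[C@@](C)(O)[C@@H](Br)C1 | target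

**Totals**
Total step count: 14. Longest linear sequence: 12 (steps 1–10, 13, 14).

**Steps most likely to fail**

Step 13. Capture of the hindered tertiary organolithium by boron may be slow. Halogen–lithium exchange at the ring bromide may compete, and a glycol oxygen may migrate in place of carbon. The fallback is a polar carbonyl addition instead of the boron-mediated union. It sets out from enyne 13 and ketone 16 and comes back at 22.
- Deprotonation of 13 with LDA (THF, −78 °C) would give the lithium acetylide F1.
- CeCl3-assisted addition to 16 would give the epimeric enynol mixture F2, because nothing controls the face of the ketone.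
- Separation on a chiral stationary phase would give the (6S)-enynol F3.
- Hydroxyl-directed trans-hydroalumination with Red-Al (THF, 0 °C) would set the E alkene and give 22.

Step 5. Backside attack may be sluggish, because the trans-fused sulfate forces a ring flip that puts the acetyl group axial on the face bromide must approach. Ionisation or elimination at the tertiary C–O bond may then take over. The fallback is displacement of an open-chain axial sulfonate in the unflipped chair. It sets out from keto diol 5 and comes back at 10.
- Selective sulfonylation of the secondary alcohol (MsCl, pyridine, 0 °C) would give the hydroxy mesylate F4.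
- Immediate silylation (TESOTf, 2,6-lutidine, −78 °C) would give the silyloxy mesylate F5.
- LiBr in DMF with heating would displace the axial mesylate with inversion and give 10.

Step 7. E/Z selectivity may be poor and addition to the hindered methyl ketone slow, with competing enolisation. The fallback fixes the alkene geometry by syn carbometalation. It sets out from 10 and comes back at 13.
- Kinetic enolisation on the methyl side (LDA, −78 °C) and trapping with PhNTf2 would give the enol triflate F6.
- Elimination with LDA would give the terminal alkyne F7.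
- Negishi carboalumination (Me3Al, Cp2ZrCl2 cat., CH2Cl2) would give the (E)-alkenylalane F8.
- Iodinolysis would give the (E)-vinyl iodide F9.
- Sonogashira coupling with trimethylsilylacetylene would give the silyl enyne F10, and K2CO3/MeOH would give 13.

**Further compounds**
F1 | step 13 | lithium acetylide of 13 | [Li]C#C/C=C(\C)[C@H]1CC[C@@](C)(O[Si](CC)(CC)CC)[C@@H](Br)C1
F2 | step 13 | enynol, mixture of C6 epimers | CC(C)=CCCC(C)(O)C#C/C=C(\C)[C@H]1CC[C@@](C)(O[Si](CC)(CC)CC)[C@@H](Br)C1
F3 | step 13 | (6S)-enynol | CC(C)=CCC[C@](C)(O)C#C/C=C(\C)[C@H]1CC[C@@](C)(O[Si](CC)(CC)CC)[C@@H](Br)C1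
F4 | step 5 | (1R,2R,5S)-5-acetyl-2-hydroxy-2-methylcyclohexyl methanesulfonate | CC(=O)[C@H]1CC[C@@](C)(O)[C@H](OS(C)(=O)=O)C1
F5 | step 5 | TES ether of F4 | CC(=O)[C@H]1CC[C@@](C)(O[Si](CC)(CC)CC)[C@H](OS(C)(=O)=O)C1
F6 | step 7 | enol triflate of 10 (methyl side) | C=C(OS(=O)(=O)C(F)(F)F)[C@H]1CC[C@@](C)(O[Si](CC)(CC)CC)[C@@H](Br)C1
F7 | step 7 | ring-bound terminal alkyne | C#C[C@H]1CC[C@@](C)(O[Si](CC)(CC)CC)[C@@H](Br)C1
F8 | step 7 | (E)-alkenyl(dimethyl)alane | C[Al](C)/C=C(\C)[C@H]1CC[C@@](C)(O[Si](CC)(CC)CC)[C@@H](Br)C1
F9 | step 7 | (E)-vinyl iodide | I/C=C(\C)[C@H]1CC[C@@](C)(O[Si](CC)(CC)CC)[C@@H](Br)C1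
F10 | step 7 | C-trimethylsilyl derivative of 13 | C[Si](C)(C)C#C/C=C(\C)[C@H]1CC[C@@](C)(O[Si](CC)(CC)CC)[C@@H](Br)C1
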